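**Plan**

1. Flavanone numbering is used (ring A: C4a, C5–C8, C8a; ring C: O1, C2, C3, C4; ring B: the catechol). Retrosynthesis: the four phenols are masked as MOM ethers, then ring C is cut at two bonds at once, O1–C8a and C4–C4a. This leaves a ring-A aryne (C4a≡C8a) and an open-chain (S)-3-aryl-3-oxypropanoic Weinreb amide that already holds O1, C2, C3, C4 and ring B.
2. The aryne precursor is an o-silylaryl triflate built from resorcinol: MOM ethers, prenyl at C6 by lithiation, oxygen at C8a by C–H borylation/oxidation, silicon at C4a by bromination and retro-Brook shift. The chain comes from methyl 3,4-dihydroxybenzoate by Claisen condensation and asymmetric transfer hydrogenation.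
3. Forward: rings A and B are bought as arenes and dressed separately, and ring C is the only ring formed. Fluoride frees an alkoxide and the aryne, O1 adds to C8a, and the carbanion left at C4a closes ring C on the amide carbonyl C4.
4. Enabling feature: C4a and C8a are neighbours on ring A and C4a lies between C8a and the C5 oxygen. The C5 and C7 oxygens therefore polarise the C4a≡C8a aryne so that the nucleophile enters at C8a and the anion sits at C4a, six atoms from C4. In addition, the prenylated phenol that precedes the aryne is symmetric about the C6···C8a axis, so its two ortho carbons are equivalent and only the 6-prenyl series can arise.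
5. Stereochemistry: the single stereocenter C2 is set by catalyst control in the transfer hydrogenation of the aryl ketone. Its C–O bond is never broken afterwards, so it passes through the annulation with retention.

Key step: step 10

**Route**

Step 1
Reactants: 1 resorcinol
Product: 2 1,3-bis(methoxymethoxy)benzene
Conditions: NaH (2.4 equiv), MOMCl (2.4 equiv), DMF, 0 °C → rt
Reagents that add atoms: chloromethyl methyl ether (MOMCl), COCCl
Why: Williamson etherification of both sodium phenoxides with the α-chloro ether gives the bis-acetal, whose ethers later serve as protecting and as directing groups.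

Step 2
Reactants: 2 1,3-bis(methoxymethoxy)benzene; 3 1-bromo-3-methylbut-2-ene (prenyl bromide)
Product: 5 1,3-bis(methoxymethoxy)-2-(3-methylbut-2-en-1-yl)benzene, via aryllithium 4 (not isolated)
Conditions: n-BuLi (1.1 equiv), THF, 0 °C → rt; then CuBr·SMe2 (0.1 equiv), 3 (1.2 equiv), −78 °C → rt
Reagents that add atoms: n-butyllithium, [Li]CCCC (supplies only the lithium of 4; 5 takes no reagent atoms)
Why: Directed ortho-metalation removes the C–H between the two chelating MOM ethers, and copper-assisted SN2 allylation of the aryllithium at the primary carbon of 3 should give the linear prenyl group.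

Step 3
Reactants: 5 1,3-bis(methoxymethoxy)-2-(3-methylbut-2-en-1-yl)benzene
Product: 7 3,5-bis(methoxymethoxy)-4-(3-methylbut-2-en-1-yl)phenol, via arylboronate 6 (not isolated)
Conditions: [Ir(OMe)(cod)]2 (1.5 mol %), 4,4'-di-tert-butyl-2,2'-bipyridine (3 mol %), B2pin2 (1.0 equiv), THF, 60 °C; then NaOH (2 M aq), H2O2 (30% aq), 0 °C → rt; NH4Cl (aq)
Reagents that add atoms: bis(pinacolato)diboron, CC1(C)OB(OC1(C)C)B1OC(C)(C)C(C)(C)O1 (boryl group of 6 only); hydrogen peroxide, OO (phenol oxygen of 7)
Why: Sterically governed iridium-catalysed aromatic C–H borylation should take the only ring C–H without an ortho substituent (para to prenyl), and alkaline peroxide oxidation of the C–B bond gives the phenol without touching the trisubstituted alkene.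

Step 4
Reactants: 7 3,5-bis(methoxymethoxy)-4-(3-methylbut-2-en-1-yl)phenol
Product: 8 2-bromo-3,5-bis(methoxymethoxy)-4-(3-methylbut-2-en-1-yl)phenol
Conditions: NBS (1.0 equiv), CH2Cl2, −78 °C
Reagents that add atoms: N-bromosuccinimide, O=C1CCC(=O)N1Br
Why: Electrophilic aromatic bromination at either of the two equivalent phenol ortho carbons, each activated by three oxygens, should be much faster than attack on the prenyl double bond at low temperature.

Step 5
Reactants: 8 2-bromo-3,5-bis(methoxymethoxy)-4-(3-methylbut-2-en-1-yl)phenol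
Product: 12 3,5-bis(methoxymethoxy)-4-(3-methylbut-2-en-1-yl)-2-(trimethylsilyl)phenyl trifluoromethanesulfonate, via silyl ether 9 (not isolated), via aryllithium 10 (not isolated), via lithium phenoxide 11 (not isolated)
Conditions: HMDS, THF, 70 °C; evaporate; n-BuLi (1.1 equiv), THF, −100 → −78 °C; Tf2O (1.2 equiv), −100 → −78 °C; NaHCO3 (aq)
Reagents that add atoms: hexamethyldisilazane, C[Si](C)(C)N[Si](C)(C)C; trifluoromethanesulfonic anhydride, O=S(=O)(OS(=O)(=O)C(F)(F)F)C(F)(F)F; n-butyllithium, [Li]CCCC (lithium of 10 and 11 only)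
Why: This is the standard assembly of an o-silylaryl triflate: O-silylation, bromine–lithium exchange, 1,3 O-to-C silyl shift (retro-Brook rearrangement) driven by phenoxide formation, then O-triflation.

Step 6
Reactants: 13 methyl 3,4-dihydroxybenzoate
Product: 14 methyl 3,4-bis(methoxymethoxy)benzoate
Conditions: NaH (2.4 equiv), MOMCl (2.4 equiv), DMF, 0 °C → rt
Reagents that add atoms: chloromethyl methyl ether (MOMCl), COCCl
Why: Williamson etherification of both catechol oxygens as in step 1, with the non-enolisable methyl ester left untouched.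

Step 7
Reactants: 14 methyl 3,4-bis(methoxymethoxy)benzoate; 15 N-methoxy-N-methylacetamide
Product: 17 3-[3,4-bis(methoxymethoxy)phenyl]-N-methoxy-N-methyl-3-oxopropanamide, via lithium enolate 16 (not isolated)
Conditions: 15 (2.5 equiv), LiN(i-Pr)2 (2.5 equiv), THF, −78 °C; then 14, −78 → −20 °C; NH4Cl (aq)
Reagents that add atoms: lithium diisopropylamide, [Li]N(C(C)C)C(C)C (lithium of 16 only; 17 takes no reagent atoms)
Why: Crossed Claisen condensation in which the preformed amide enolate acylates on the non-enolisable aryl ester and excess enolate deprotonates the β-keto amide, which drives the equilibrium.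

Step 8
Reactants: 17 3-[3,4-bis(methoxymethoxy)phenyl]-N-methoxy-N-methyl-3-oxopropanamide
Product: 18 (3S)-3-[3,4-bis(methoxymethoxy)phenyl]-3-hydroxy-N-methoxy-N-methylpropanamide
Conditions: RuCl[(S,S)-TsDPEN](p-cymene) (1 mol %), HCO2H/Et3N (5:2), DMF, 40 °C
Reagents that add atoms: none
Why: Noyori–Ikariya asymmetric transfer hydrogenation of an aryl ketone, in which the (S,S)-ligand should deliver hydride to the face that gives the (S)-carbinol as it does for acetophenone-type substrates (catalyst control), while amide and acetals are inert.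

Step 9
Reactants: 18 (3S)-3-[3,4-bis(methoxymethoxy)phenyl]-3-hydroxy-N-methoxy-N-methylpropanamide
Product: 19 (3S)-3-[3,4-bis(methoxymethoxy)phenyl]-N-methoxy-N-methyl-3-(trimethylsilyloxy)propanamide
Conditions: 1-(trimethylsilyl)imidazole (1.5 equiv), CH2Cl2, rt; non-aqueous work-up
Reagents that add atoms: 1-(trimethylsilyl)imidazole, C[Si](C)(C)n1ccnc1
Why: Neutral silyl transfer from the N-silylimidazole turns the secondary hydroxyl into a latent, proton-free alkoxide without touching the stereocenter.

Step 10
Reactants: 19 (3S)-3-[3,4-bis(methoxymethoxy)phenyl]-N-methoxy-N-methyl-3-(trimethylsilyloxy)propanamide; 12 3,5-bis(methoxymethoxy)-4-(3-methylbut-2-en-1-yl)-2-(trimethylsilyl)phenyl trifluoromethanesulfonate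
Product: 24 (2S)-2-[3,4-bis(methoxymethoxy)phenyl]-5,7-bis(methoxymethoxy)-6-(3-methylbut-2-en-1-yl)-2,3-dihydro-4H-chromen-4-one, via potassium alkoxide 20 (not isolated), via aryne 21 (not isolated), via arylpotassium 22 (not isolated), via hemiaminal alkoxide 23 (not isolated)
Conditions: KF (3 equiv), 18-crown-6 (3 equiv), THF, 0 °C → rt, 12 (1.3 equiv) added slowly; then NH4Cl (aq)
Reagents that add atoms: potassium fluoride, [K+].[F-] (its potassium stands only in 20, 22 and 23; 24 takes no reagent atoms)
Why: Proposed new method: fluoride strips silicon from both partners, giving alkoxide 20 and, by loss of triflate from the desilylated arene, aryne 21; the alkoxide oxygen adds to the aryne carbon remote from the C5 oxygen (the future C8a), the aryl anion 22 so formed sits at C4a and attacks the amide carbonyl to give 23, which releases the ketone. The closest known reaction types are the fluoride-induced annulations of o-silylaryl triflates with methyl salicylates (to xanthones) and with β-amino esters (to 2,3-dihydroquinolin-4-ones), and the closure of chroman-4-ones by an aryllithium on a tethered Weinreb amide (Parham cyclisation); an aliphatic β-oxy amide has not been used as the partner. Ring C closes by 6-exo-trig attack of the C4a carbanion on C4 (the C4–C4a bond) after the intermolecular O1–C8a bond has formed. No stereocenter is created: C2 comes from 19 with its C–O bond intact, so its configuration is retained, and the C4 centre of 23 is lost on collapse. The step needs regioselective addition, secured by the inductive pull of the C5 and C7 oxygens as in 3,5-dialkoxybenzynes; it needs acylation to outrun protonation of 22, secured by the silyl ether as a proton-free alkoxide source and by the weakly acidic amide α-hydrogens; and it needs a medium that does not stay basic, secured by the slight excess of 12, whose silicon takes up residual alkoxide and amide anion.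

Step 11
Reactants: 24 (2S)-2-[3,4-bis(methoxymethoxy)phenyl]-5,7-bis(methoxymethoxy)-6-(3-methylbut-2-en-1-yl)-2,3-dihydro-4H-chromen-4-one
Product: 25 (2S)-2-(3,4-dihydroxyphenyl)-5,7-dihydroxy-6-(3-methylbut-2-en-1-yl)-2,3-dihydro-4H-chromen-4-one
Conditions: HCl (3 M aq)/MeOH (1:4), 40 °C, short reaction time
Reagents that add atoms: none
Why: Acid-catalysed acetal exchange with methanol removes all four MOM groups as dimethoxymethane, and in the absence of base C2 should not open by β-elimination while a short reaction time limits protonation of the prenyl alkene.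

**Compound list**

1 | resorcinol | Oc1cccc(O)c1 | starting material
2 | 1,3-bis(methoxymethoxy)benzene | COCOc1cccc(OCOC)c1 | intermediate
3 | 1-bromo-3-methylbut-2-ene (prenyl bromide) | CC(C)=CCBr | starting material
4 | [2,6-bis(methoxymethoxy)phenyl]lithium | [Li]c1c(OCOC)cccc1OCOC | intermediate (not isolated)
5 | 1,3-bis(methoxymethoxy)-2-(3-methylbut-2-en-1-yl)benzene | COCOc1cccc(OCOC)c1CC=C(C)C | intermediate
6 | 2-[3,5-bis(methoxymethoxy)-4-(3-methylbut-2-en-1-yl)phenyl]-4,4,5,5-tetramethyl-1,3,2-dioxaborolane | COCOc1cc(B2OC(C)(C)C(C)(C)O2)cc(OCOC)c1CC=C(C)C | intermediate (not isolated)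
7 | 3,5-bis(methoxymethoxy)-4-(3-methylbut-2-en-1-yl)phenol | COCOc1cc(O)cc(OCOC)c1CC=C(C)C | intermediate
8 | 2-bromo-3,5-bis(methoxymethoxy)-4-(3-methylbut-2-en-1-yl)phenol | COCOc1cc(O)c(Br)c(OCOC)c1CC=C(C)C | intermediate
9 | [2-bromo-3,5-bis(methoxymethoxy)-4-(3-methylbut-2-en-1-yl)phenoxy]trimethylsilane | COCOc1cc(O[Si](C)(C)C)c(Br)c(OCOC)c1CC=C(C)C | intermediate (not isolated)
10 | [2,4-bis(methoxymethoxy)-3-(3-methylbut-2-en-1-yl)-6-(trimethylsilyloxy)phenyl]lithium | COCOc1cc(O[Si](C)(C)C)c([Li])c(OCOC)c1CC=C(C)C | intermediate (not isolated)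
11 | lithium 3,5-bis(methoxymethoxy)-4-(3-methylbut-2-en-1-yl)-2-(trimethylsilyl)phenolate | COCOc1cc([O-])c([Si](C)(C)C)c(OCOC)c1CC=C(C)C.[Li+] | intermediate (not isolated)
12 | 3,5-bis(methoxymethoxy)-4-(3-methylbut-2-en-1-yl)-2-(trimethylsilyl)phenyl trifluoromethanesulfonate | COCOc1cc(OS(=O)(=O)C(F)(F)F)c([Si](C)(C)C)c(OCOC)c1CC=C(C)C | intermediate
13 | methyl 3,4-dihydroxybenzoate | COC(=O)c1ccc(O)c(O)c1 | starting material
14 | methyl 3,4-bis(methoxymethoxy)benzoate | COC(=O)c1ccc(OCOC)c(OCOC)c1 | intermediate
15 | N-methoxy-N-methylacetamide | CC(=O)N(C)OC | starting material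
16 | lithium 1-[methoxy(methyl)amino]ethen-1-olate | C=C(O[Li])N(C)OC | intermediate (not isolated)
17 | 3-[3,4-bis(methoxymethoxy)phenyl]-N-methoxy-N-methyl-3-oxopropanamide | CON(C)C(=O)CC(=O)c1ccc(OCOC)c(OCOC)c1 | intermediate
18 | (3S)-3-[3,4-bis(methoxymethoxy)phenyl]-3-hydroxy-N-methoxy-N-methylpropanamide | CON(C)C(=O)C[C@@H](c1ccc(OCOC)c(OCOC)c1)O | intermediate
19 | (3S)-3-[3,4-bis(methoxymethoxy)phenyl]-N-methoxy-N-methyl-3-(trimethylsilyloxy)propanamide | CON(C)C(=O)C[C@@H](c1ccc(OCOC)c(OCOC)c1)O[Si](C)(C)C | intermediate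
20 | potassium (1S)-1-[3,4-bis(methoxymethoxy)phenyl]-3-[methoxy(methyl)amino]-3-oxopropan-1-olate | CON(C)C(=O)C[C@@H](c1ccc(OCOC)c(OCOC)c1)[O-].[K+] | intermediate (not isolated)
21 | 3,5-bis(methoxymethoxy)-4-(3-methylbut-2-en-1-yl)benzyne (triple bond between the future C4a and C8a) | COCOC1=CC#CC(OCOC)=C1CC=C(C)C | intermediate (not isolated)
22 | (3S)-3-[3,4-bis(methoxymethoxy)phenyl]-3-[3,5-bis(methoxymethoxy)-4-(3-methylbut-2-en-1-yl)-2-potassiophenoxy]-N-methoxy-N-methylpropanamide | CON(C)C(=O)C[C@@H](c1ccc(OCOC)c(OCOC)c1)Oc1cc(OCOC)c(CC=C(C)C)c(OCOC)c1[K] | intermediate (not isolated)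
23 | potassium (2S)-2-[3,4-bis(methoxymethoxy)phenyl]-4-[methoxy(methyl)amino]-5,7-bis(methoxymethoxy)-6-(3-methylbut-2-en-1-yl)chroman-4-olate (C4 undefined) | CC(C)=CCc1c(OCOC)cc2c(c1OCOC)C([O-])(N(C)OC)C[C@@H](c1ccc(OCOC)c(OCOC)c1)O2.[K+] | intermediate (not isolated)
24 | (2S)-2-[3,4-bis(methoxymethoxy)phenyl]-5,7-bis(methoxymethoxy)-6-(3-methylbut-2-en-1-yl)-2,3-dihydro-4H-chromen-4-one | CC(C)=CCc1c(OCOC)cc2c(c1OCOC)C(=O)C[C@@H](c1ccc(OCOC)c(OCOC)c1)O2 | intermediate
25 | (2S)-2-(3,4-dihydroxyphenyl)-5,7-dihydroxy-6-(3-methylbut-2-en-1-yl)-2,3-dihydro-4H-chromen-4-one | CC(C)=CCc1c(O)cc2c(c1O)C(=O)C[C@@H](c1ccc(O)c(O)c1)O2 | target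

**Count and risks**

Total steps: 11. Longest linear sequence: 7 steps (steps 1–5, 10, 11); the second branch (steps 6–9) joins at step 10.

Steps most likely to fail:

1. Step 10 (proposed new method). The aryl anion 22 may take a proton from C3–H faster than it acylates, after which β-elimination of the aryloxide destroys the ether. The hindered secondary alkoxide may add too slowly to the aryne, so that aryne self-consumption wins. Base left in the flask may open ring C by β-elimination and erode the configuration at C2. The fallback uses known chemistry, sets out from 17 and 8 and returns at 24. Ketone 17 is reduced as in step 8 but with RuCl[(R,R)-TsDPEN](p-cymene) to (3R)-3-[3,4-bis(methoxymethoxy)phenyl]-3-hydroxy-N-methoxy-N-methylpropanamide F1. Mitsunobu etherification of bromophenol 8 with F1 (PPh3, diisopropyl azodicarboxylate, toluene, 0 °C) should give, with inversion, the (3S)-aryl ether F2. Treatment with t-BuLi (2 equiv, THF, −100 °C) exchanges bromine for lithium, and the aryllithium F3 closes onto the Weinreb amide (Parham cyclisation), forming the same C4–C4a bond and giving 24 after NH4Cl quench.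

2. Step 11. The prenyl double bond may be protonated and the cation captured by the freshly liberated 5- or 7-hydroxyl (chroman formation), or acid may open and reclose ring C with loss of enantiopurity. The fallback sets out from 24 and returns at 25. The acetals are removed without Brønsted acid by silyl transfer: TMSOTf and 2,2'-bipyridyl in CH2Cl2 at 0 °C should convert the four aryl MOM ethers into the tetrakis(trimethylsilyl) ether F4, which is hydrolysed to 25 by adding water at room temperature.

3. Step 4. Electrophilic bromine may attack the prenyl double bond, or a second bromination may occur at the other ortho carbon. The fallback sets out from 7 and returns at 12, bringing in silicon by directed metalation instead of by way of a halide. Phenol 7 is carbamoylated (NaH, ClC(O)NEt2, THF) to the aryl diethylcarbamate F5. s-BuLi/TMEDA (THF, −78 °C) lithiates one of the two equivalent carbons between the carbamate and a MOM ether to give the aryllithium F6, and TMSCl gives the o-silyl carbamate F7. LiAlH4 (THF, 0 °C) cleaves the carbamate to the 2-silylphenol F8, and Tf2O/pyridine (CH2Cl2, −78 → 0 °C) gives 12.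

**Further compounds**

F1 | step 10 | (3R)-3-[3,4-bis(methoxymethoxy)phenyl]-3-hydroxy-N-methoxy-N-methylpropanamide | CON(C)C(=O)C[C@H](c1ccc(OCOC)c(OCOC)c1)O
F2 | step 10 | (3S)-3-[3,4-bis(methoxymethoxy)phenyl]-3-[2-bromo-3,5-bis(methoxymethoxy)-4-(3-methylbut-2-en-1-yl)phenoxy]-N-methoxy-N-methylpropanamide | CON(C)C(=O)C[C@@H](c1ccc(OCOC)c(OCOC)c1)Oc1cc(OCOC)c(CC=C(C)C)c(OCOC)c1Br
F3 | step 10 | (3S)-3-[3,4-bis(methoxymethoxy)phenyl]-3-[2-lithio-3,5-bis(methoxymethoxy)-4-(3-methylbut-2-en-1-yl)phenoxy]-N-methoxy-N-methylpropanamide | CON(C)C(=O)C[C@@H](c1ccc(OCOC)c(OCOC)c1)Oc1cc(OCOC)c(CC=C(C)C)c(OCOC)c1[Li]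
F4 | step 11 | (2S)-2-[3,4-bis(trimethylsilyloxy)phenyl]-6-(3-methylbut-2-en-1-yl)-5,7-bis(trimethylsilyloxy)-2,3-dihydro-4H-chromen-4-one | CC(C)=CCc1c(O[Si](C)(C)C)cc2c(c1O[Si](C)(C)C)C(=O)C[C@@H](c1ccc(O[Si](C)(C)C)c(O[Si](C)(C)C)c1)O2
F5 | step 4 | 3,5-bis(methoxymethoxy)-4-(3-methylbut-2-en-1-yl)phenyl diethylcarbamate | CCN(CC)C(=O)Oc1cc(OCOC)c(CC=C(C)C)c(OCOC)c1
F6 | step 4 | 2-lithio-3,5-bis(methoxymethoxy)-4-(3-methylbut-2-en-1-yl)phenyl diethylcarbamate | CCN(CC)C(=O)Oc1cc(OCOC)c(CC=C(C)C)c(OCOC)c1[Li]
F7 | step 4 | 3,5-bis(methoxymethoxy)-4-(3-methylbut-2-en-1-yl)-2-(trimethylsilyl)phenyl diethylcarbamate | CCN(CC)C(=O)Oc1cc(OCOC)c(CC=C(C)C)c(OCOC)c1[Si](C)(C)C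
F8 | step 4 | 3,5-bis(methoxymethoxy)-4-(3-methylbut-2-en-1-yl)-2-(trimethylsilyl)phenol | COCOc1cc(O)c([Si](C)(C)C)c(OCOC)c1CC=C(C)C
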